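Numbering follows the 2(3H)-naphthalenone core (ring A: C1–C4, C4a, C8a; ring B: C4a–C8, C8a). Everything rests on cutting ring B at C4a–C8a and C5–C6: an intramolecular Diels–Alder reaction of a linear, axially chiral vinylallenyl ketone closes both rings in one operation. It exploits the heteroannular dienone C7=C8–C8a=C1–C2=O, which is the footprint of a vinylallene diene, and transfers the allene axis to the all-cis C4a-methyl, C5-methyl and C6-oxygen triad. The precursor is an acyclic (E)-1-boryl-1,3,4-trien-6-one tethered to an (E)-trisubstituted alkene; the C6 boron becomes the hydroxyl that is acylated with the dienoic acid.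

Key step: step 10

Remark: 2 is the isomer with the two methyl groups cis. The allene axis of 14 and 15 is (aR) and is encoded in the SMILES on the central allene carbon.

Step 1
Reactants: 1 methyl (R)-glycidate; 2 (E)-2-bromobut-2-ene
Product: 5 methyl (2R,4E)-2-hydroxy-4-methylhex-4-enoate, via butenyllithium 3 (not isolated), via butenylmagnesium bromide 4 (not isolated)
Conditions: 2, t-BuLi (2 equiv), Et2O, −78 °C; MgBr2·OEt2, −78 to 0 °C; CuI (10 mol %), 1, THF, −40 °C; sat. NH4Cl
Reagents that add atoms: none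
Why: Copper-catalysed SN2 opening of the glycidic ester at its CH2 carbon by an alkenyl Grignard reagent (made by halogen–lithium exchange with retention of geometry) should give the (E)-trisubstituted alkene, while the stereocentre of 1 is carried over untouched as the later C3 carbinol.

Step 2
Reactants: 5 methyl (2R,4E)-2-hydroxy-4-methylhex-4-enoate
Product: 6 methyl (2R,4E)-2-[(tert-butyldimethylsilyl)oxy]-4-methylhex-4-enoate
Conditions: TBSCl, imidazole, DMF, rt
Reagents that add atoms: tert-butyldimethylsilyl chloride, CC(C)(C)[Si](C)(C)Cl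
Why: Silylation of the secondary alcohol gives a silyl ether that should survive every later step until the final fluoride treatment.

Step 3
Reactants: 6 methyl (2R,4E)-2-[(tert-butyldimethylsilyl)oxy]-4-methylhex-4-enoate
Product: 8 ethyl (2E,4R,6E)-4-[(tert-butyldimethylsilyl)oxy]-6-methylocta-2,6-dienoate, via silyloxy aldehyde 7 (not isolated)
Conditions: i-Bu2AlH (1.05 equiv), CH2Cl2, −78 °C; then Ph3P=CHCO2Et, −78 °C to rt
Reagents that add atoms: ethyl (triphenylphosphoranylidene)acetate, CCOC(=O)C=P(c1ccccc1)(c1ccccc1)c1ccccc1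
Why: Half-reduction of the α-silyloxy ester followed in the same flask by Wittig olefination with a stabilised ylide should give the (E)-enoate without isolating the epimerisable aldehyde.

Step 4
Reactants: 8 ethyl (2E,4R,6E)-4-[(tert-butyldimethylsilyl)oxy]-6-methylocta-2,6-dienoate
Product: 9 (2E,4R,6E)-4-[(tert-butyldimethylsilyl)oxy]-6-methylocta-2,6-dien-1-ol
Conditions: i-Bu2AlH (2.2 equiv), CH2Cl2, −78 °C
Reagents that add atoms: none
Why: 1,2-Reduction of the enoate with an aluminium hydride gives the primary (E)-allylic alcohol needed for directed epoxidation.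

Step 5
Reactants: 9 (2E,4R,6E)-4-[(tert-butyldimethylsilyl)oxy]-6-methylocta-2,6-dien-1-ol
Product: 10 [(2R,3S)-3-[(1R,3E)-1-[(tert-butyldimethylsilyl)oxy]-3-methylpent-3-en-1-yl]oxiran-2-yl]methanol
Conditions: Ti(OiPr)4 (10 mol %), (−)-diethyl D-tartrate (12 mol %), t-BuOOH, 4 Å MS, CH2Cl2, −20 °C
Reagents that add atoms: tert-butyl hydroperoxide, CC(C)(C)OO
Why: Sharpless asymmetric epoxidation with the D-tartrate ligand should deliver oxygen under reagent control to the face that makes the carbinol-bearing oxirane carbon (R), the centre that later becomes the allene axis, and it leaves the isolated trisubstituted alkene untouched.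

Step 6
Reactants: 10 [(2R,3S)-3-[(1R,3E)-1-[(tert-butyldimethylsilyl)oxy]-3-methylpent-3-en-1-yl]oxiran-2-yl]methanol
Product: 11 (2S,3S)-3-[(1R,3E)-1-[(tert-butyldimethylsilyl)oxy]-3-methylpent-3-en-1-yl]oxirane-2-carbaldehyde
Conditions: Dess–Martin periodinane, NaHCO3, CH2Cl2, 0 °C to rt
Reagents that add atoms: none
Why: Buffered Dess–Martin oxidation of the primary alcohol should give the epoxy aldehyde without opening the oxirane.

Step 7
Reactants: 11 (2S,3S)-3-[(1R,3E)-1-[(tert-butyldimethylsilyl)oxy]-3-methylpent-3-en-1-yl]oxirane-2-carbaldehyde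
Product: 12 (2R,3S)-2-ethynyl-3-[(1R,3E)-1-[(tert-butyldimethylsilyl)oxy]-3-methylpent-3-en-1-yl]oxirane
Conditions: dimethyl (1-diazo-2-oxopropyl)phosphonate, K2CO3, MeOH, 0 °C to rt
Reagents that add atoms: dimethyl (1-diazo-2-oxopropyl)phosphonate, COP(=O)(OC)C(=[N+]=[N-])C(C)=O
Why: The Ohira–Bestmann variant of the Seyferth–Gilbert homologation converts the aldehyde into the terminal alkyne under mild carbonate conditions that should leave the oxirane and its propargylic configuration intact.

Step 8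
Reactants: 12 (2R,3S)-2-ethynyl-3-[(1R,3E)-1-[(tert-butyldimethylsilyl)oxy]-3-methylpent-3-en-1-yl]oxirane; 13 (E)-1,2-bis(4,4,5,5-tetramethyl-1,3,2-dioxaborolan-2-yl)ethene
Product: 14 (aR,1E,6S,7R,9E)-7-[(tert-butyldimethylsilyl)oxy]-9-methyl-1-(4,4,5,5-tetramethyl-1,3,2-dioxaborolan-2-yl)undeca-1,3,4,9-tetraen-6-ol
Conditions: Pd(PPh3)4 (5 mol %), 13 (3 equiv), THF/H2O (10:1), rt
Reagents that add atoms: none
Why: Suzuki-type coupling of a propargylic oxirane: anti-SN2' oxidative addition of zerovalent palladium gives an allenylpalladium alkoxide that takes one alkenyl group from 13 and reductively eliminates with retention, so the (R) oxirane carbon is relayed to the (aR) allene axis and the (E) alkenylboronate geometry is kept.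

Step 9
Reactants: 14 (aR,1E,6S,7R,9E)-7-[(tert-butyldimethylsilyl)oxy]-9-methyl-1-(4,4,5,5-tetramethyl-1,3,2-dioxaborolan-2-yl)undeca-1,3,4,9-tetraen-6-ol
Product: 15 (aR,1E,7R,9E)-7-[(tert-butyldimethylsilyl)oxy]-9-methyl-1-(4,4,5,5-tetramethyl-1,3,2-dioxaborolan-2-yl)undeca-1,3,4,9-tetraen-6-one
Conditions: Dess–Martin periodinane, NaHCO3, CH2Cl2, 0 °C
Reagents that add atoms: none
Why: Dess–Martin oxidation of the α-allenic alcohol gives the allenyl ketone under neutral, base-free conditions that should not erode the axis by γ-deprotonation.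

Step 10
Reactants: 15 (aR,1E,7R,9E)-7-[(tert-butyldimethylsilyl)oxy]-9-methyl-1-(4,4,5,5-tetramethyl-1,3,2-dioxaborolan-2-yl)undeca-1,3,4,9-tetraen-6-one
Product: 17 (3R,4aR,5R,6S)-3-[(tert-butyldimethylsilyl)oxy]-6-hydroxy-4a,5-dimethyl-4,4a,5,6-tetrahydronaphthalen-2(3H)-one, via allylboronate 16 (not isolated)
Conditions: PhMe (0.005 M), BHT (cat.), 90 °C; then THF, pH 7 phosphate buffer, 30% H2O2, 0 °C
Reagents that add atoms: hydrogen peroxide, OO
Why: Thermal, concerted, suprafacial [4+2] cycloaddition in which the vinylallene C6=C7–C8=C8a (C8a is the central allene carbon) is the 4π partner and the tethered (E)-trisubstituted alkene C4a=C5 the 2π partner; the closest known reaction type is the intramolecular Diels–Alder reaction of vinylallenes, here with a 1-boryl diene terminus that is oxidised in the same flask. Ring B is closed by the cycloaddition itself and ring A by the three-atom tether C2–C3–C4 in a type 1 mode, the distal allene double bond remaining as C8a=C1, so the C7=C8–C8a=C1–C2=O dienone arises directly. Because C1 lies on the allene axis beyond C8a, the tether can only reach from the exo side; this places the C4a and C5 methyl groups endo and, with the (E)-boronate on the outside of C6, makes boron and both methyl groups cis, while the (E) alkene fixes C4a relative to C5. The absolute sense is fixed by the (aR) axis, since the dienophile must add to the diene face on which the C2 carbonyl carbon sits; the C3 silyloxy centre is a spectator that can lie pseudo-equatorial in the forming ring A with the angular methyl axial. The step needs the axial and alkene geometries to survive (neutral, dilute conditions) and a regiochemistry that the short tether enforces. H2O2 at pH 7 should then convert the allylic C–B bond into the C6–OH bond with retention.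

Step 11
Reactants: 18 (R)-4-benzyl-3-propionyloxazolidin-2-one; 19 acetaldehyde
Product: 21 (R)-4-benzyl-3-[(2R,3S)-3-hydroxy-2-methylbutanoyl]oxazolidin-2-one, via boron enolate 20 (not isolated)
Conditions: Bu2BOTf, i-Pr2NEt, CH2Cl2, −78 to 0 °C; 19, −78 to 0 °C; pH 7 buffer, MeOH, H2O2
Reagents that add atoms: none
Why: Evans syn-aldol reaction: the (Z)-boron enolate adds to acetaldehyde through a chair Zimmerman–Traxler transition state on the face left open by the auxiliary, which should set both side-chain stereocentres as the (2R,3S)-syn pair.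

Step 12
Reactants: 21 (R)-4-benzyl-3-[(2R,3S)-3-hydroxy-2-methylbutanoyl]oxazolidin-2-one
Product: 22 (R)-4-benzyl-3-[(2R,3S)-3-[(tert-butyldimethylsilyl)oxy]-2-methylbutanoyl]oxazolidin-2-one
Conditions: TBSOTf, 2,6-lutidine, CH2Cl2, −78 to 0 °C
Reagents that add atoms: tert-butyldimethylsilyl trifluoromethanesulfonate, CC(C)(C)[Si](C)(C)OS(=O)(=O)C(F)(F)F
Why: Silylation of the β-hydroxy imide with the silyl triflate and a hindered base avoids retro-aldol cleavage and protects the alcohol for the later esterification.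

Step 13
Reactants: 22 (R)-4-benzyl-3-[(2R,3S)-3-[(tert-butyldimethylsilyl)oxy]-2-methylbutanoyl]oxazolidin-2-one
Product: 23 (2S,3S)-3-[(tert-butyldimethylsilyl)oxy]-2-methylbutan-1-ol
Conditions: LiBH4, MeOH (1 equiv), THF, 0 °C
Reagents that add atoms: none
Why: Reductive cleavage of the N-acyl oxazolidinone with LiBH4 releases the primary alcohol and the auxiliary without touching the silyl ether or either stereocentre.

Step 14
Reactants: 23 (2S,3S)-3-[(tert-butyldimethylsilyl)oxy]-2-methylbutan-1-ol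
Product: 24 (2R,3S)-3-[(tert-butyldimethylsilyl)oxy]-2-methylbutanal
Conditions: Dess–Martin periodinane, NaHCO3, CH2Cl2, 0 °C to rt
Reagents that add atoms: none
Why: Dess–Martin oxidation gives the α-methyl aldehyde under neutral conditions that should not epimerise it.

Step 15
Reactants: 24 (2R,3S)-3-[(tert-butyldimethylsilyl)oxy]-2-methylbutanal
Product: 25 ethyl (2E,4E,6S,7S)-7-[(tert-butyldimethylsilyl)oxy]-6-methylocta-2,4-dienoate
Conditions: triethyl 4-phosphonocrotonate, LiN(SiMe3)2, THF, −78 to 0 °C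
Reagents that add atoms: triethyl (E)-4-phosphonocrotonate, CCOC(=O)/C=C/CP(=O)(OCC)OCC
Why: Vinylogous Horner–Wadsworth–Emmons olefination with the stabilised phosphonate anion should form the new C4=C5 alkene with (E) geometry and give the (2E,4E)-dienoate at low temperature without epimerising C6.

Step 16
Reactants: 25 ethyl (2E,4E,6S,7S)-7-[(tert-butyldimethylsilyl)oxy]-6-methylocta-2,4-dienoate
Product: 26 (2E,4E,6S,7S)-7-[(tert-butyldimethylsilyl)oxy]-6-methylocta-2,4-dienoic acid
Conditions: LiOH, THF/MeOH/H2O, rt; then 1 M HCl to pH 4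
Reagents that add atoms: lithium hydroxide, [Li+].[OH-]
Why: Saponification of the ethyl ester gives the free dienoic acid, and the secondary silyl ether tolerates hydroxide and brief mild acidification.

Step 17
Reactants: 26 (2E,4E,6S,7S)-7-[(tert-butyldimethylsilyl)oxy]-6-methylocta-2,4-dienoic acid; 17 (3R,4aR,5R,6S)-3-[(tert-butyldimethylsilyl)oxy]-6-hydroxy-4a,5-dimethyl-4,4a,5,6-tetrahydronaphthalen-2(3H)-one
Product: 28 6-O-[(2E,4E,6S,7S)-7-[(tert-butyldimethylsilyl)oxy]-6-methylocta-2,4-dienoyl] derivative of 17, via mixed anhydride 27 (not isolated)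
Conditions: 2,4,6-trichlorobenzoyl chloride, Et3N, THF, rt; then 17, DMAP, PhMe, rt to 40 °C
Reagents that add atoms: none
Why: Yamaguchi esterification through the mixed anhydride and the acylpyridinium ion should acylate the hindered secondary allylic C6 alcohol with retention, the C3 oxygen being masked as its silyl ether.

Step 18
Reactants: 28 6-O-[(2E,4E,6S,7S)-7-[(tert-butyldimethylsilyl)oxy]-6-methylocta-2,4-dienoyl] derivative of 17
Product: 29 (1R,2S,7R,8aR)-7-hydroxy-1,8a-dimethyl-6-oxo-1,2,6,7,8,8a-hexahydronaphthalen-2-yl (2E,4E,6S,7S)-7-hydroxy-6-methylocta-2,4-dienoate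
Conditions: HF·pyridine, pyridine, THF, 0 °C to rt
Reagents that add atoms: none
Why: Fluoride-mediated cleavage of both silyl ethers under buffered, non-basic conditions should leave the allylic ester, the dienone and the α-hydroxy ketone intact.

Compound list
1 | methyl (2R)-oxirane-2-carboxylate (methyl (R)-glycidate) | COC(=O)[C@H]1CO1 | starting material
2 | (E)-2-bromobut-2-ene (methyl groups cis) | C/C=C(\C)Br | starting material
3 | but-2-en-2-yllithium, methyl groups cis | C/C=C(\C)[Li] | intermediate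
4 | but-2-en-2-ylmagnesium bromide, methyl groups cis | C/C=C(\C)[Mg]Br | intermediate
5 | methyl (2R,4E)-2-hydroxy-4-methylhex-4-enoate | COC(=O)[C@H](O)C/C(C)=C/C | intermediate
6 | methyl (2R,4E)-2-[(tert-butyldimethylsilyl)oxy]-4-methylhex-4-enoate | COC(=O)[C@H](O[Si](C)(C)C(C)(C)C)C/C(C)=C/C | intermediate
7 | (2R,4E)-2-[(tert-butyldimethylsilyl)oxy]-4-methylhex-4-enal | O=C[C@H](O[Si](C)(C)C(C)(C)C)C/C(C)=C/C | intermediate
8 | ethyl (2E,4R,6E)-4-[(tert-butyldimethylsilyl)oxy]-6-methylocta-2,6-dienoate | CCOC(=O)/C=C/[C@H](O[Si](C)(C)C(C)(C)C)C/C(C)=C/C | intermediate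
9 | (2E,4R,6E)-4-[(tert-butyldimethylsilyl)oxy]-6-methylocta-2,6-dien-1-ol | OC/C=C/[C@H](O[Si](C)(C)C(C)(C)C)C/C(C)=C/C | intermediate
10 | [(2R,3S)-3-[(1R,3E)-1-[(tert-butyldimethylsilyl)oxy]-3-methylpent-3-en-1-yl]oxiran-2-yl]methanol | OC[C@H]1O[C@@H]1[C@H](O[Si](C)(C)C(C)(C)C)C/C(C)=C/C | intermediate
11 | (2S,3S)-3-[(1R,3E)-1-[(tert-butyldimethylsilyl)oxy]-3-methylpent-3-en-1-yl]oxirane-2-carbaldehyde | O=C[C@H]1O[C@@H]1[C@H](O[Si](C)(C)C(C)(C)C)C/C(C)=C/C | intermediate
12 | (2R,3S)-2-ethynyl-3-[(1R,3E)-1-[(tert-butyldimethylsilyl)oxy]-3-methylpent-3-en-1-yl]oxirane | C#C[C@H]1O[C@@H]1[C@H](O[Si](C)(C)C(C)(C)C)C/C(C)=C/C | intermediate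
13 | (E)-1,2-bis(4,4,5,5-tetramethyl-1,3,2-dioxaborolan-2-yl)ethene | CC1(C)OB(/C=C/B2OC(C)(C)C(C)(C)O2)OC1(C)C | starting material
14 | (aR,1E,6S,7R,9E)-7-[(tert-butyldimethylsilyl)oxy]-9-methyl-1-(4,4,5,5-tetramethyl-1,3,2-dioxaborolan-2-yl)undeca-1,3,4,9-tetraen-6-ol | CC1(C)OB(/C=C/C=[C@]=C[C@H](O)[C@H](O[Si](C)(C)C(C)(C)C)C/C(C)=C/C)OC1(C)C | intermediate
15 | (aR,1E,7R,9E)-7-[(tert-butyldimethylsilyl)oxy]-9-methyl-1-(4,4,5,5-tetramethyl-1,3,2-dioxaborolan-2-yl)undeca-1,3,4,9-tetraen-6-one | CC1(C)OB(/C=C/C=[C@]=CC(=O)[C@H](O[Si](C)(C)C(C)(C)C)C/C(C)=C/C)OC1(C)C | intermediate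
16 | (3R,4aR,5S,6S)-3-[(tert-butyldimethylsilyl)oxy]-4a,5-dimethyl-6-(4,4,5,5-tetramethyl-1,3,2-dioxaborolan-2-yl)-4,4a,5,6-tetrahydronaphthalen-2(3H)-one | CC1(C)OB(OC1(C)C)[C@H]2C=CC3=CC(=O)[C@H](O[Si](C)(C)C(C)(C)C)C[C@]3(C)[C@H]2C | intermediate
17 | (3R,4aR,5R,6S)-3-[(tert-butyldimethylsilyl)oxy]-6-hydroxy-4a,5-dimethyl-4,4a,5,6-tetrahydronaphthalen-2(3H)-one | O[C@H]1C=CC2=CC(=O)[C@H](O[Si](C)(C)C(C)(C)C)C[C@]2(C)[C@H]1C | intermediate
18 | (R)-4-benzyl-3-propionyloxazolidin-2-one | CCC(=O)N1C(=O)OC[C@H]1Cc1ccccc1 | starting material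
19 | acetaldehyde | CC=O | starting material
20 | dibutylboron (Z)-enolate of 18 | C/C=C(\OB(CCCC)CCCC)N1C(=O)OC[C@H]1Cc1ccccc1 | intermediate
21 | (R)-4-benzyl-3-[(2R,3S)-3-hydroxy-2-methylbutanoyl]oxazolidin-2-one | C[C@H](O)[C@@H](C)C(=O)N1C(=O)OC[C@H]1Cc1ccccc1 | intermediate
22 | (R)-4-benzyl-3-[(2R,3S)-3-[(tert-butyldimethylsilyl)oxy]-2-methylbutanoyl]oxazolidin-2-one | C[C@H](O[Si](C)(C)C(C)(C)C)[C@@H](C)C(=O)N1C(=O)OC[C@H]1Cc1ccccc1 | intermediate
23 | (2S,3S)-3-[(tert-butyldimethylsilyl)oxy]-2-methylbutan-1-ol | C[C@H](O[Si](C)(C)C(C)(C)C)[C@@H](C)CO | intermediate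
24 | (2R,3S)-3-[(tert-butyldimethylsilyl)oxy]-2-methylbutanal | C[C@H](O[Si](C)(C)C(C)(C)C)[C@@H](C)C=O | intermediate
25 | ethyl (2E,4E,6S,7S)-7-[(tert-butyldimethylsilyl)oxy]-6-methylocta-2,4-dienoate | C[C@H](O[Si](C)(C)C(C)(C)C)[C@@H](C)/C=C/C=C/C(=O)OCC | intermediate
26 | (2E,4E,6S,7S)-7-[(tert-butyldimethylsilyl)oxy]-6-methylocta-2,4-dienoic acid | C[C@H](O[Si](C)(C)C(C)(C)C)[C@@H](C)/C=C/C=C/C(=O)O | intermediate
27 | mixed anhydride of 26 and 2,4,6-trichlorobenzoic acid | C[C@H](O[Si](C)(C)C(C)(C)C)[C@@H](C)/C=C/C=C/C(=O)OC(=O)c1c(Cl)cc(Cl)cc1Cl | intermediate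
28 | 6-O-[(2E,4E,6S,7S)-7-[(tert-butyldimethylsilyl)oxy]-6-methylocta-2,4-dienoyl] derivative of 17 | C[C@H](O[Si](C)(C)C(C)(C)C)[C@@H](C)/C=C/C=C/C(=O)O[C@H]1C=CC2=CC(=O)[C@H](O[Si](C)(C)C(C)(C)C)C[C@]2(C)[C@H]1C | intermediate
29 | (1R,2S,7R,8aR)-7-hydroxy-1,8a-dimethyl-6-oxo-1,2,6,7,8,8a-hexahydronaphthalen-2-yl (2E,4E,6S,7S)-7-hydroxy-6-methylocta-2,4-dienoate | C[C@H](O)[C@@H](C)/C=C/C=C/C(=O)O[C@H]1C=CC2=CC(=O)[C@H](O)C[C@]2(C)[C@H]1C | target

Total step count: 18. Longest linear sequence: 12 steps (steps 1–10, 17 and 18); the side-chain acid takes steps 11–16.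

Steps most likely to fail

Step 10. The allenyl ketone 15 may lose axial purity by reversible γ-deprotonation, or may oligomerise faster than it closes onto the unactivated trisubstituted alkene. The fallback runs the cycloaddition one oxidation level lower and sets out from 14, whose axis cannot epimerise. Heating 14 (PhMe, 110 °C) should give, by the same exo-tethered [4+2], the bicyclic dienyl alcohol boronate F1. Dess–Martin oxidation of its ring A allylic hydroxyl then gives allylboronate 16, where the route is rejoined and the buffered H2O2 oxidation to 17 follows as in step 10.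

Step 8. The bis-boronate 13 may couple twice, or the oxirane may open directly and protodeboronation may compete with clean anti-SN2' transfer of one alkenyl group. The fallback sets out from 12 and brings the two carbons in as an alkyne. Pd(PPh3)4/CuI-catalysed anti-SN2' coupling of 12 with ethynyltrimethylsilane should give the silylated allenynol F2, and K2CO3 in MeOH should remove the silyl group to give the terminal allenynol F3. Hydroboration of the terminal alkyne with pinacolborane, catalysed by dicyclohexylborane, then installs the (E)-alkenylboronate and returns to 14.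

Step 17. Acylation of the C6 hydroxyl of 17 may be sluggish because it is shielded by the cis C5 and C4a methyl groups, and the activated dienoate may isomerise under forcing conditions. The fallback sets out from 17 and forms the ester bond with a small acid before the diene is completed. Acylation of 17 with (E)-4-(diethoxyphosphoryl)but-2-enoic acid (EDC·HCl, DMAP, CH2Cl2) should give the phosphonocrotonate ester F4. Its lithium salt (LiN(SiMe3)2, THF, −78 °C) should then undergo Horner–Wadsworth–Emmons olefination with aldehyde 24 and return to 28.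

Further compounds
F1 | step 10 | (2S,3R,4aR,5S,6S)-3-[(tert-butyldimethylsilyl)oxy]-4a,5-dimethyl-6-(4,4,5,5-tetramethyl-1,3,2-dioxaborolan-2-yl)-2,3,4,4a,5,6-hexahydronaphthalen-2-ol | CC1(C)OB(OC1(C)C)[C@H]2C=CC3=C[C@H](O)[C@H](O[Si](C)(C)C(C)(C)C)C[C@]3(C)[C@H]2C
F2 | step 8 | (aR,6S,7R,9E)-7-[(tert-butyldimethylsilyl)oxy]-9-methyl-1-(trimethylsilyl)undeca-3,4,9-trien-1-yn-6-ol | C[Si](C)(C)C#CC=[C@]=C[C@H](O)[C@H](O[Si](C)(C)C(C)(C)C)C/C(C)=C/C
F3 | step 8 | (aR,6S,7R,9E)-7-[(tert-butyldimethylsilyl)oxy]-9-methylundeca-3,4,9-trien-1-yn-6-ol | C#CC=[C@]=C[C@H](O)[C@H](O[Si](C)(C)C(C)(C)C)C/C(C)=C/C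
F4 | step 17 | 6-O-[(E)-4-(diethoxyphosphoryl)but-2-enoyl] derivative of 17 | CCOP(=O)(OCC)C/C=C/C(=O)O[C@H]1C=CC2=CC(=O)[C@H](O[Si](C)(C)C(C)(C)C)C[C@]2(C)[C@H]1C
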